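The synthesis rests on cutting C1''–C2'', the bond between the benzylic CH2 on C6 of ring A and the vinylic CH of the side chain. C6 lies between C5–OH and C7–OH of an acylphloroglucinol ring, so a C6–CH2–NMe2 group is a latent ortho-quinone methide (C6=C1''H2, C7=O). In the last step the unprotected Mannich base of (+)-taxifolin meets an (E)-alkenylboronic acid. Boron docks on O7 and N, and the C–N bond breaks. The alkenyl group then moves from boron onto C1'' with rearomatisation and retention of geometry, giving the target without any protecting group. The C3'' methyl and the E geometry come from syn-methylalumination of a terminal alkyne.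

Key step: step 5

Assumption: (+)-(2R,3R)-taxifolin (dihydroquercetin) is bought as the single enantiomer, so C2 and C3 come from the chiral pool and only have to be preserved; flavanonol numbering is used, with ring B as C1'–C6' and the side chain as C1''–C8''.

Step 1
Reactants: 1 methyl hex-5-ynoate
Product: 2 2-methylhept-6-yn-2-ol
Conditions: MeMgBr (3.3 equiv), THF, 0 °C to rt; sat. aq. NH4Cl
Reagents that add atoms: methylmagnesium bromide, C[Mg]Br
Why: Double Grignard addition to the ester gives the tertiary alcohol, while a third equivalent is used up by the acetylenic C–H, which is restored on quench.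

Step 2
Reactants: 2 2-methylhept-6-yn-2-ol
Product: 4 (E)-2,6-dimethyl-7-(4,4,5,5-tetramethyl-1,3,2-dioxaborolan-2-yl)hept-6-en-2-ol, via alkenylalane 3 (not isolated)
Conditions: Me3Al (3.0 equiv), Cp2ZrCl2 (0.25 equiv), CH2Cl2, 0 °C to rt; volatiles off in vacuo; MeOBpin (3 equiv), THF, 0 °C to rt; aq. Rochelle salt
Reagents that add atoms: trimethylaluminium, C[Al](C)C; 2-methoxy-4,4,5,5-tetramethyl-1,3,2-dioxaborolane, COB1OC(C)(C)C(C)(C)O1
Why: Negishi zirconium-catalysed methylalumination adds CH3 and Al syn across the terminal alkyne with Al on the terminal carbon (the hydroxyl is first masked as its dimethylaluminium alkoxide), which installs the C3'' methyl and fixes the E geometry, and the known transmetalation of alkenylalanes with an alkoxy(pinacolato)borane then replaces Al by B with retention.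

Step 3
Reactants: 4 (E)-alkenyl pinacol boronate
Product: 5 [(E)-6-hydroxy-2,6-dimethylhept-1-en-1-yl]boronic acid
Conditions: NaIO4 (3 equiv), NH4OAc (3 equiv), acetone/H2O 1:1, rt
Reagents that add atoms: water, O
Why: Periodate glycol cleavage of the released pinacol pulls the hydrolysis equilibrium of the boronate to the free boronic acid under buffered conditions that leave the alkene and the tertiary alcohol alone.

Step 4
Reactants: 6 (+)-(2R,3R)-taxifolin
Product: 7 (2R,3R)-6-[(dimethylamino)methyl]taxifolin
Conditions: CH2(NMe2)2 (1.0 equiv), 1,4-dioxane, 20 °C, Ar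
Reagents that add atoms: bis(dimethylamino)methane, CN(C)CN(C)C
Why: Mannich aminomethylation (electrophilic aromatic substitution by CH2=NMe2+ released from the aminal by the acidic C7–OH) should pick C6 of ring A, which is flanked by the free C5–OH and C7–OH and is less shielded than C8 (next to O1 and under the C2 aryl group), should stop at the mono-adduct with one equivalent because the product is tied up as an internal O7–H···N salt, and leaves C2 and C3 untouched at room temperature without added base.

Step 5
Reactants: 7 (2R,3R)-6-[(dimethylamino)methyl]taxifolin; 5 [(E)-6-hydroxy-2,6-dimethylhept-1-en-1-yl]boronic acid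
Product: 10 (2R,3R)-6-[(2E)-7-hydroxy-3,7-dimethyloct-2-en-1-yl]taxifolin (target), via O7–B–N chelate 8 (not isolated), via boron-bound ortho-quinone methide 9 (not isolated)
Conditions: 5 (2.2 equiv), 4 Å MS, degassed 1,4-dioxane, 70 °C, Ar; aqueous work-up at pH 5
Reagents that add atoms: none
Why: Boronic acid 5 condenses with the acidic C7–OH of 7 and is clamped by the neighbouring NMe2 group to give the six-membered O7–B–N chelate 8, in which boron is tetracoordinate and nitrogen has become a leaving group; heterolysis of the C1''–N bond, pushed by O1 and C5–OH of ring A, gives the boron-bound ortho-quinone methide 9 (C6=C1''H2, C7=O→B), the alkenyl group shifts from boron to C1'' through a six-membered array (B, O7, C7, C6, C1'', C2''), which forms C1''–C2'' and rearomatises ring A, and aqueous work-up hydrolyses the remaining B–O and B–N bonds. The closest known reaction types are the conjugate addition of alkenylboronates to ortho-quinone methides generated in situ from ortho-hydroxybenzyl ethers and alcohols, the thermal generation of such quinone methides from phenolic Mannich bases, and the Petasis borono-Mannich reaction of salicylaldehydes, which uses the same phenol-bound tetracoordinate boron. No ring of the target is closed (the chelate ring of 8 is temporary) and no stereocentre is made; C2 and C3 are spectators under these nearly neutral conditions, and transfer from tetracoordinate boron goes with retention at C2'', so the E geometry set in step 2 is carried over. The step needs chemoselectivity for C-alkenylation over capture of the quinone methide by C8 of a second flavanonol, by the amine or by hydroxyl groups; O- and N-capture are reversible, and intramolecular delivery from the pre-formed chelate should outrun bimolecular attack by C8. The second equivalent of 5 reversibly esterifies the ring B catechol, which shields it from oxidation and from quinone-methide-type opening at C2, and it is washed off on work-up. Attachment at C6 rather than C8 is inherited from 7.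

Compound list
1 | methyl hex-5-ynoate | C#CCCCC(=O)OC | starting material
2 | 2-methylhept-6-yn-2-ol | C#CCCCC(C)(C)O | intermediate
3 | dimethyl[(E)-6-(dimethylaluminiooxy)-2,6-dimethylhept-1-en-1-yl]alane | C/C(=C\[Al](C)C)CCCC(C)(C)O[Al](C)C | intermediate
4 | (E)-2,6-dimethyl-7-(4,4,5,5-tetramethyl-1,3,2-dioxaborolan-2-yl)hept-6-en-2-ol | C/C(=C\B1OC(C)(C)C(C)(C)O1)CCCC(C)(C)O | intermediate
5 | [(E)-6-hydroxy-2,6-dimethylhept-1-en-1-yl]boronic acid | C/C(=C\B(O)O)CCCC(C)(C)O | intermediate
6 | (+)-(2R,3R)-taxifolin | Oc1cc2c(c(O)c1)C(=O)[C@H](O)[C@@H](c1ccc(O)c(O)c1)O2 | starting material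
7 | (2R,3R)-6-[(dimethylamino)methyl]taxifolin | CN(C)Cc1c(O)cc2c(c1O)C(=O)[C@H](O)[C@@H](c1ccc(O)c(O)c1)O2 | intermediate
8 | zwitterionic O7–B–N chelate of 7 with 5 (six-membered ring C6–C1''–N–B–O7–C7; boron carries OH and the E-alkenyl group) | C/C(=C\[B-]1(O)Oc2cc3c(c(O)c2C[N+]1(C)C)C(=O)[C@H](O)[C@@H](c1ccc(O)c(O)c1)O3)CCCC(C)(C)O | intermediate
9 | ortho-quinone methide (C6=C1''H2, C7=O) with O7 bound to B(OH)(NMe2)(E-alkenyl) | C=C1C(=[O+][B-](O)(N(C)C)/C=C(\C)CCCC(C)(C)O)C=C2C(=C1O)C(=O)[C@H](O)[C@@H](c1ccc(O)c(O)c1)O2 | intermediate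
10 | (2R,3R)-2-(3,4-dihydroxyphenyl)-3,5,7-trihydroxy-6-[(2E)-7-hydroxy-3,7-dimethyloct-2-en-1-yl]chroman-4-one | C/C(=C\Cc1c(O)cc2c(c1O)C(=O)[C@H](O)[C@@H](c1ccc(O)c(O)c1)O2)CCCC(C)(C)O | target

Total step count: 5. Longest linear sequence: 4 steps (1, 2, 3, 5).

Steps most likely to fail

Step 5. Three processes may interfere:
- The quinone methide may be captured by ring A of a second molecule (methylene bridging).
- Alkenyl transfer may be slowed because boron is held by the catechol or by the C4=O/C5–OH pair.
- C2 may epimerise on prolonged heating.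

The fallback sets out from 7 and 5 and returns at 10. It moves the union from quinone methide chemistry to a palladium-catalysed sp3–sp2 cross-coupling on a fully masked core. Ac2O/pyridine at 0 °C to rt should turn 7 into the penta-O-acetyl Mannich base F1. Ethyl chloroformate in CH2Cl2 should cleave the benzylic C–N bond (von Braun-type dealkylation) to the 6-chloromethyl pentaacetate F2. Suzuki–Miyaura coupling of F2 with 5 (Pd(OAc)2/SPhos, anhydrous K3PO4, THF, 40 °C) is a known benzyl halide/alkenylboron coupling that keeps the alkene geometry, and it should give the coupled pentaacetate F3. K2CO3 in degassed MeOH at 0 °C followed by acidification should remove the five acetates and give 10.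

Step 4. Site selectivity between C6 and C8 may be poor, and double aminomethylation may occur. The fallback sets out from 6, uses 5 and returns at 10. It hands site control from the innate reactivity of ring A to a tether on O5.
- TBSCl/imidazole/DMF should silylate every hydroxyl except the chelated C5–OH, giving the 3,7,3',4'-tetra-O-TBS ether F4.
- PhB(OH)2, paraformaldehyde and catalytic propionic acid in refluxing toluene (boronic-acid-templated ortho-hydroxymethylation of phenols) can deliver formaldehyde only to the single free ortho position of C5–OH, which is C6. This gives the O5/C6-fused 2-phenyl-4H-1,3,2-dioxaborin F5.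
- Exchange with pinacol in THF frees the 6-hydroxymethyl-5-phenol F6.
- Heating F6 with 5 in dioxane runs the same quinone methide/boronate union, now through C5=O, to the coupled tetrasilyl ether F7.
- Et3N·3HF in THF then gives 10.

Step 2. The aluminium-to-boron exchange may be incomplete or unselective (methyl instead of alkenyl transfer), and the alkenyl metal may be protonated on work-up. The fallback sets out from 2 (through alane 3) and returns at 4. The alane is quenched with iodine in THF at −30 °C, the standard end of a methylalumination, to give the (E)-vinyl iodide F8. The C–B bond is then made by Miyaura borylation (B2pin2, PdCl2(PPh3)2, PPh3, KOPh, toluene, 50 °C) with retention, giving 4.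

Further compounds
F1 | step 5 | (2R,3R)-3,5,7,3',4'-penta-O-acetyl-6-[(dimethylamino)methyl]taxifolin | CN(C)Cc1c(OC(C)=O)cc2c(c1OC(C)=O)C(=O)[C@H](OC(C)=O)[C@@H](c1ccc(OC(C)=O)c(OC(C)=O)c1)O2
F2 | step 5 | (2R,3R)-3,5,7,3',4'-penta-O-acetyl-6-(chloromethyl)taxifolin | ClCc1c(OC(C)=O)cc2c(c1OC(C)=O)C(=O)[C@H](OC(C)=O)[C@@H](c1ccc(OC(C)=O)c(OC(C)=O)c1)O2
F3 | step 5 | (2R,3R)-3,5,7,3',4'-penta-O-acetyl-6-[(2E)-7-hydroxy-3,7-dimethyloct-2-en-1-yl]taxifolin | C/C(=C\Cc1c(OC(C)=O)cc2c(c1OC(C)=O)C(=O)[C@H](OC(C)=O)[C@@H](c1ccc(OC(C)=O)c(OC(C)=O)c1)O2)CCCC(C)(C)O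
F4 | step 4 | (2R,3R)-3,7,3',4'-tetra-O-(tert-butyldimethylsilyl)taxifolin | CC(C)(C)[Si](C)(C)Oc1cc2c(c(O)c1)C(=O)[C@H](O[Si](C)(C)C(C)(C)C)[C@@H](c1ccc(O[Si](C)(C)C(C)(C)C)c(O[Si](C)(C)C(C)(C)C)c1)O2
F5 | step 4 | O5/C6-fused 2-phenyl-4H-1,3,2-dioxaborin of (2R,3R)-3,7,3',4'-tetra-O-TBS-taxifolin | C1OB(c2ccccc2)Oc2c1c(O[Si](C)(C)C(C)(C)C)cc1c2C(=O)[C@H](O[Si](C)(C)C(C)(C)C)[C@@H](c2ccc(O[Si](C)(C)C(C)(C)C)c(O[Si](C)(C)C(C)(C)C)c2)O1
F6 | step 4 | (2R,3R)-3,7,3',4'-tetra-O-TBS-6-(hydroxymethyl)taxifolin | OCc1c(O[Si](C)(C)C(C)(C)C)cc2c(c1O)C(=O)[C@H](O[Si](C)(C)C(C)(C)C)[C@@H](c1ccc(O[Si](C)(C)C(C)(C)C)c(O[Si](C)(C)C(C)(C)C)c1)O2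
F7 | step 4 | (2R,3R)-3,7,3',4'-tetra-O-TBS-6-[(2E)-7-hydroxy-3,7-dimethyloct-2-en-1-yl]taxifolin | C/C(=C\Cc1c(O[Si](C)(C)C(C)(C)C)cc2c(c1O)C(=O)[C@H](O[Si](C)(C)C(C)(C)C)[C@@H](c1ccc(O[Si](C)(C)C(C)(C)C)c(O[Si](C)(C)C(C)(C)C)c1)O2)CCCC(C)(C)O
F8 | step 2 | (E)-7-iodo-2,6-dimethylhept-6-en-2-ol | C/C(=C\I)CCCC(C)(C)O
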